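I decided to reckon these flasks by hand with one quantity before trusting any integration of them.

    starting material + target → side product B (k1 = 0.081 /M/s)
    starting material + partner → target (k2 = 0.35 /M/s)
    2 rival reagent → homo dimer (k3 = 16 /M/s)
    starting material + rival reagent → side product A (k4 = 0.39 /M/s)
    starting material → decomposition product (k5 = 6.9 × 10⁻⁵ /s)

in all of them: partner 2.00 equiv; rival reagent 0.800 equiv

| charge | starting material | time | remark |
|---|---|---|---|
| eta | 22 mM (fed, over 25.0 s) | 50 s | all but starting material at the start; starting material goes in evenly over 25.0 s, the run ends at 50 s |
| theta | 22 mM |  | a single well-mixed tank run continuously and read at steady state, 150 s in it on average |
| delta | 22 mM |  | one stirred flow tank at steady state, fed with the mixture as stated, mean residence time 50 s |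
| beta | 22 mM | 50 s | a closed flask charged with all of it at once and left for 50 s |

- in percentages every species weighs as the starting material in it: one side product B counts as two
- where a step has two of a species, its rate is k times that concentration squared, and two are used at each turn
- the stated concentrations are those of everything mixed, before any reaction; amounts are the same in each set-up
- the feed brings no volume worth counting
- run time (eta): 50 s

1. the set-up with the highest amount of target at the outlet or at the end, in percent of the starting material put in ("none" if the first two lie within 2 percentage points) (eta / theta / delta / beta / none)
2. amount of target at the outlet or at the end, in percent of the starting material put in, eta
3. amount of target at the outlet or at the end, in percent of the starting material put in, theta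
4. amount of target at the outlet or at the end, in percent of the starting material put in, delta
5. amount of target at the outlet or at the end, in percent of the starting material put in, beta

I asked first where each flask was heading. With partner at 2.00 equiv, starting material is the limiting reagent and target is where the main step leads, so the question was how far along that road each flask got. The partner makes the main step pseudo-first-order, and that gave me the contact number, a Damköhler number: the constant of the main step times the charged partner times the time starting material spends in the flask, 0.770 for beta.

With the main step alone, a closed flask converts one minus e to the minus that number, and a stirred tank converts the number over one plus itself. So beta gave 53.7% and delta 43.5%. Theta, with 2.31, gave 69.8%. In eta the starting material stays 37.5 s on average, so its number of 0.577 gave 43.8%.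

Then I added the rival reagent. At the start of beta the main step uses starting material just 2.2 times as fast as the rival path does, which looked serious. But the rival's first half-life by dimerisation is 1.78 s, far shorter than the 45 s of starting material. Integrated over beta, the rival therefore adds 0.0411 to the exponent.

Last came the partner's own loss. In beta the main step spends 26.8% of the partner charge, so the mean partner stands lower by half of that, and the contact number shrinks to 0.667. Shared with the rival, that left me 47.8% target in beta. A tank works at its outlet partner, so theta's number fell to 1.50 and its target to 60.1%, still above beta. Step 1 takes target and I left it unpriced, so both figures stood high. The decomposition step I dropped in theta. My order was theta, beta, then eta and delta.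

The forecast, from hand steps and balances, gave 38.2% for eta, 52.1% for theta, 34.7% for delta and 45.5% for beta, with theta best, holding that “side product A takes only a few percent”. Its theta and beta stood below mine.

The simulation gave 38.2% for eta, 52.1% for theta, 34.8% for delta and 45.4% for beta, with theta best. At the outlet of theta, 34.4% of the starting material was still unreacted. The neighbour of beta with 55 mM of starting material, same equivalents and time, has a contact number of 1.93. The partner's loss shrinks that to 1.51, which leaves 22.1% of its starting material. That flask held 19.9% of its starting material, 2.1 percentage points less than this reckoning, with target at 68.6%.

Its constants were chosen freely; the run is a simulation.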